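**Assumption:** the side chain in the SMILES is read as unbranched docosyl (22 carbons). The target has no stereocentre and no stereogenic double bond, so it is achiral and needs no stereocontrol. Compounds 1 and 3 are taken as catalogue compounds.

## Retrosynthetic overview

1. The chain carbon is reversed in polarity: electrophilic 1-bromodocosane 1 becomes 1-nitrodocosane 2, whose nitronate is a carbanion that carries its own leaving group.
2. Key disconnection: the ring–chain bond, made from that nitronate carbon and the free, electrophilic ring CH (C6, next to the methyl-bearing carbon) of 2-methoxy-5-methyl-1,4-benzoquinone 3.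
3. In one flask, nitronate 4 adds, adduct 5 loses nitrite to give quinone methide 6, and 6 tautomerises to target 7, with no change of oxidation level and no protecting group.
4. Ring order: no ring is formed; the only ring is bought intact as 3.

## Route

Step 1
Reactants: 1 1-bromodocosane
Product: 2 1-nitrodocosane
Conditions: AgNO2 (1.5 equiv), Et2O, 0 °C to rt, dark, 48 h; crystallisation from hexane
Reagents that add atoms: silver nitrite, [Ag+].[O-]N=O
Why: Victor Meyer reaction, a silver-assisted SN2 displacement of an unhindered primary bromide by ambident nitrite that gives mainly the N-alkylated nitroalkane (the minor docosyl nitrite is removed on crystallisation); no stereocentre is formed.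

Step 2
Reactants: 2 1-nitrodocosane; 3 2-methoxy-5-methylcyclohexa-2,5-diene-1,4-dione (2-methoxy-5-methyl-1,4-benzoquinone)
Product: 7 3-docosyl-5-methoxy-2-methylcyclohexa-2,5-diene-1,4-dione, via potassium nitronate 4 (not isolated), via nitroalkyl hydroquinone 5 (not isolated), via hydroxy quinone methide 6 (not isolated)
Conditions: 2 (1.1 equiv), KOt-Bu (1.05 equiv), THF–DMF 4:1, 0 °C, 20 min; then 3 (1.0 equiv) in THF, −40 °C, 1 h, then rt, 2 h, N2, dark; AcOH quench
Reagents that add atoms: none
Why: Proposed new method: nitronate 4, the nucleophilic form of the chain carbon that is an electrophile in bromide 1, adds in Michael fashion to C6 of quinone 3 (the only ring CH that is beta to a carbonyl and is not the electron-rich alpha-carbon of the methoxy enone), the adduct aromatises to the monoanion of hydroquinone 5 (its benzylic stereocentre is racemic and is erased in the next event), the ortho-phenoxide expels nitrite to give ortho-quinone methide 6, and 6 is simply the tautomer of 7 and relaxes to it by proton transfer from the C4 hydroxyl to the exocyclic carbon, so the alkylation is redox-neutral and leaves only KNO2; the closest known reaction types are the base-mediated tandem Michael addition and nitrous acid elimination of primary nitroalkanes with ene-1,4-diones, and the expulsion of a benzylic leaving group from ortho-hydroxybenzyl compounds to form ortho-quinone methides.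

## Compound list

1 | 1-bromodocosane (unbranched C22 primary bromide) | CCCCCCCCCCCCCCCCCCCCCCBr | starting material
2 | 1-nitrodocosane | CCCCCCCCCCCCCCCCCCCCCC[N+](=O)[O-] | intermediate
3 | 2-methoxy-5-methylcyclohexa-2,5-diene-1,4-dione (2-methoxy-5-methyl-1,4-benzoquinone) | COC1=CC(=O)C(C)=CC1=O | starting material
4 | potassium docosane-1-nitronate (potassium salt of aci-1-nitrodocosane; formed in the flask) | CCCCCCCCCCCCCCCCCCCCCC=[N+]([O-])[O-].[K+] | intermediate
5 | 5-methoxy-2-methyl-3-(1-nitrodocosyl)benzene-1,4-diol (racemic at the nitro-bearing carbon; present in the flask as its potassium phenoxide) | CCCCCCCCCCCCCCCCCCCCCC([N+](=O)[O-])c1c(C)c(O)cc(OC)c1O | intermediate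
6 | 6-docosylidene-4-hydroxy-2-methoxy-5-methylcyclohexa-2,4-dien-1-one (ortho-quinone methide; exocyclic double-bond geometry not controlled and of no consequence) | CCCCCCCCCCCCCCCCCCCCCC=C1C(C)=C(O)C=C(OC)C1=O | intermediate
7 | 3-docosyl-5-methoxy-2-methylcyclohexa-2,5-diene-1,4-dione (achiral) | CCCCCCCCCCCCCCCCCCCCCCC1=C(C)C(=O)C=C(OC)C1=O | target

## Step count and risks

Total step count: 2.
Longest linear sequence: 2 steps (1 → 2 → 7); quinone 3 enters in step 2.

The route has only two steps, so both are ranked, and the key step is listed under its two separate failure points.

**Most likely to fail: step 2, the carbon–carbon bond formation.** Nitronate 4 may not add cleanly at C6 of 3. It could attack the methoxy-bearing carbon, transfer an electron, or let the quinone decay under base. The fallback sets out from quinone 3 and comes back to the route at 7.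
- Quinone 3 and commercial docosanal (CCCCCCCCCCCCCCCCCCCCCC=O) are irradiated in benzene at rt under N2. The excited quinone abstracts the aldehyde hydrogen, and the nucleophilic acyl radical, again a reversed-polarity form of the aldehyde carbon, recombines at C6 (photo-Friedel–Crafts acylation). This gives 1-(2,5-dihydroxy-3-methoxy-6-methylphenyl)docosan-1-one F1.
- Ionic hydrogenation with Et3SiH (3 equiv) in CF3CO2H at rt reduces the electron-rich aryl ketone to 3-docosyl-5-methoxy-2-methylbenzene-1,4-diol F2.
- Ag2O with Na2SO4 in Et2O at rt oxidises F2 to 7.

**Second: step 2, nitrite loss and tautomerisation.** Adduct 5 may form, but quinone methide 6 could dimerise or be attacked by nucleophiles faster than it relaxes to 7, or 7 could suffer in the basic medium. The fallback sets out from 5 and comes back at 7.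
- The reaction is stopped at −40 °C with AcOH and crude 5 is treated with NaBH4 (4 equiv) in EtOH–THF at 0 °C to rt.
- In this basic hydride medium the phenoxide expels nitrite and hydride traps 6 at its exocyclic carbon as soon as it forms. This is the known borohydride reduction of ortho-quinone methides generated in situ.
- The product is 3-docosyl-5-methoxy-2-methylbenzene-1,4-diol F2, the same compound as in the first fallback, which Ag2O in Et2O oxidises to 7.

**Third: step 1.** The nitrite ester may dominate, or the waxy bromide may react sluggishly. The fallback sets out from 1 and comes back at 2.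
- NaN3 in DMF at 60 °C gives 1-azidodocosane F3.
- Hydrogenation (H2, 1 atm, Pd/C, THF–EtOH) gives docosan-1-amine F4.
- mCPBA (3.5 equiv) in refluxing 1,2-dichloroethane oxidises the primary amine through the hydroxylamine and nitroso stages to nitroalkane 2.

## Further compounds

F1 | step 2 | 1-(2,5-dihydroxy-3-methoxy-6-methylphenyl)docosan-1-one | CCCCCCCCCCCCCCCCCCCCCC(=O)c1c(C)c(O)cc(OC)c1O
F2 | step 2 | 3-docosyl-5-methoxy-2-methylbenzene-1,4-diol | CCCCCCCCCCCCCCCCCCCCCCc1c(C)c(O)cc(OC)c1O
F3 | step 1 | 1-azidodocosane | CCCCCCCCCCCCCCCCCCCCCCN=[N+]=[N-]
F4 | step 1 | docosan-1-amine | CCCCCCCCCCCCCCCCCCCCCCN
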